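**Direct plan (as a thought)**

A direct plan would take 2,4,6-trihydroxybenzaldehyde A1 as the ring A source, cap two hydroxyls of A1 as MOM ethers, iodinate beside the free phenol and exchange iodide for methoxide (NaOMe, CuI) to reach aldehyde A2, join A2 to the prenylated mandelate A3 by a Mitsunobu reaction to give ether A4, close ring C of A4 to the flavonol A5 by carbene-catalysed acylation, and remove the MOM groups.
Its weakest steps would be:
- the iodination–methoxylation pair: with the MOM capping it would spend three operations on one methoxy group, and whether iodine enters beside the phenol or between the two MOM ethers would be left to chance;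
- the Mitsunobu etherification: a chelated phenol flanked by formyl and methoxy groups would have to displace a secondary benzylic α-hydroxy ester, so the O1–C2 bond would form slowly if at all;
- the ring C closure: acylation of a Breslow intermediate by a plain methyl ester would have no close precedent, would compete with aldol attack of the ester α-C–H on the aldehyde, and would be risked on the most advanced material.

**Plan of the new route**

Cuts: C4a–C5 and C8–C8a, which remove C5–C8 of ring A as the four carbons of a 3-alkoxycyclobutene-1,2-dione (allyl semisquarate 10), and C2–C1' (Negishi coupling); what is left is 3-hydroxy-4-pyranone.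
Order of rings: ring B (4-iodophenol) and ring C (pyromeconic acid 3) are bought; ring A is made last, on the C5=C6 bond of the pyranone, by thermal ring expansion of a 4-methoxy-4-(pyranon-6-yl)cyclobutenone.
Enabling feature: ring A is a hydroquinone monomethyl ether (C5–OH para to C8–OMe, with C6–H and C7–O between them and C4a–C8a shared with ring C), which is exactly what a semisquarate delivers to a C=C bond; ring C with its 3-OH is a 3-hydroxy-4-pyranone.
The carbinol carbon that is bonded to C8a can only become C8, so the 8-methoxy (not 6-methoxy) pattern follows from connectivity; no arene is iodinated or methoxylated, no O1–C2 ether is made and no C3–C4 bond is closed.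

Key step: step 7

Assumption: 3-hydroxy-4H-pyran-4-one (pyromeconic acid, 3) is taken as a purchasable compound (it is otherwise the decarboxylation product of comenic acid, made from kojic acid); the target has no stereocentre, and the racemic stereocentres of 9, 12, 13 and 15 are all erased.

**Route**

Step 1
Reactants: 1 4-iodophenol
Product: 2 1-iodo-4-[(3-methylbut-2-en-1-yl)oxy]benzene
Conditions: prenyl bromide (1.1 equiv), K2CO3 (1.5 equiv), acetone, reflux
Reagents that add atoms: prenyl bromide (1-bromo-3-methylbut-2-ene), CC(C)=CCBr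
Why: Williamson ether synthesis at the only acidic site should give the aryl prenyl ether, and the prenyl group is then carried unchanged to the target.

Step 2
Reactants: 3 3-hydroxy-4H-pyran-4-one (pyromeconic acid)
Product: 4 3-[(tert-butyldimethylsilyl)oxy]-4H-pyran-4-one
Conditions: TBSCl (1.2 equiv), imidazole (2.0 equiv), DMF, rt
Reagents that add atoms: tert-butyldimethylsilyl chloride (TBSCl), CC(C)(C)[Si](C)(C)Cl
Why: O-silylation of the acidic enol should give an isolable silyl ether of the 3-hydroxy-4-pyranone class, which masks the future 3-OH against the bases of steps 3 and 6 and can be removed without acid.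

Step 3
Reactants: 4 3-[(tert-butyldimethylsilyl)oxy]-4H-pyran-4-one; 2 1-iodo-4-[(3-methylbut-2-en-1-yl)oxy]benzene
Product: 6 3-[(tert-butyldimethylsilyl)oxy]-2-{4-[(3-methylbut-2-en-1-yl)oxy]phenyl}-4H-pyran-4-one, via bis(pyranon-2-yl)zinc 5 (not isolated)
Conditions: TMP2Zn·2MgCl2·2LiCl (0.6 equiv; TMP = 2,2,6,6-tetramethylpiperidin-1-yl; commercial THF solution), THF, −30 °C; then 2 (0.9 equiv), Pd(dba)2 (3 mol %), P(2-furyl)3 (6 mol %), 25 → 40 °C
Reagents that add atoms: none
Why: Directed zincation followed by Negishi coupling: with MgCl2 on the carbonyl the zinc amide should remove the most acidic ring hydrogen, C2–H between the ring oxygen and the silyloxy group (the counterpart of C2 of a chromone), and zerovalent palladium then couples diorganozinc 5 with aryl iodide 2 without touching the silyl or prenyl ether.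

Step 4
Reactants: 7 squaric acid (3,4-dihydroxycyclobut-3-ene-1,2-dione)
Product: 8 3,4-bis(prop-2-en-1-yloxy)cyclobut-3-ene-1,2-dione (diallyl squarate)
Conditions: allyl alcohol (10 equiv), toluene, reflux, Dean–Stark trap
Reagents that add atoms: allyl alcohol (prop-2-en-1-ol), C=CCO
Why: Azeotropic esterification of the strongly acidic vinylogous diacid, the way simple dialkyl squarates are made, should give the diallyl ester well below the temperature of any Claisen shift.

Step 5
Reactants: 8 3,4-bis(prop-2-en-1-yloxy)cyclobut-3-ene-1,2-dione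
Product: 10 3-(prop-2-en-1-yloxy)cyclobut-3-ene-1,2-dione (allyl semisquarate), via 4-hydroxy-2,3-bis(allyloxy)cyclobutenone 9 (not isolated)
Conditions: LiAlH(OtBu)3 (1.05 equiv), THF, −20 °C; aq. NH4Cl work-up; then conc. HCl (cat.), CH2Cl2, rt
Reagents that add atoms: none
Why: 1,2-Reduction of one squarate carbonyl by the bulky hydride followed by acid-catalysed allylic transposition with loss of allyl alcohol is the standard conversion of a dialkyl squarate into a 3-alkoxycyclobutenedione, and it puts hydrogen on the carbon that becomes C6; the stereocentre of 9 disappears.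

Step 6
Reactants: 6 3-[(tert-butyldimethylsilyl)oxy]-2-{4-[(3-methylbut-2-en-1-yl)oxy]phenyl}-4H-pyran-4-one; 10 3-(prop-2-en-1-yloxy)cyclobut-3-ene-1,2-dione
Product: 13 (±)-3-[(tert-butyldimethylsilyl)oxy]-6-[1-methoxy-4-oxo-2-(prop-2-en-1-yloxy)cyclobut-2-en-1-yl]-2-{4-[(3-methylbut-2-en-1-yl)oxy]phenyl}-4H-pyran-4-one, via 6-lithiopyranone 11 (not isolated), via lithium cyclobutenolate 12 (not isolated)
Conditions: LiTMP (1.15 equiv, from 2,2,6,6-tetramethylpiperidine and n-BuLi), THF, −78 °C, 20 min; then 10 (1.3 equiv), THF, −78 °C; then MeOTf (2.0 equiv), −78 → −20 °C; aq. NaHCO3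
Reagents that add atoms: methyl trifluoromethanesulfonate (MeOTf), COS(=O)(=O)C(F)(F)F
Why: Deprotonative lithiation, carbonyl addition and O-alkylation: LiTMP should remove C6–H, the only remaining hydrogen α to the ring oxygen (the site lithium amides attack in 3-substituted chromones and N-alkyl-4-pyridones), vinyllithium 11 adds 1,2 to the carbonyl of 10 next to the allyloxy carbon because the other carbonyl is a deactivated vinylogous ester, and MeOTf caps lithium alkoxide 12 cold, the new quaternary stereocentre forming as a racemate that step 7 erases.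

Step 7
Reactants: 13 (±)-3-[(tert-butyldimethylsilyl)oxy]-6-[1-methoxy-4-oxo-2-(prop-2-en-1-yloxy)cyclobut-2-en-1-yl]-2-{4-[(3-methylbut-2-en-1-yl)oxy]phenyl}-4H-pyran-4-one
Product: 16 3-[(tert-butyldimethylsilyl)oxy]-5-hydroxy-8-methoxy-2-{4-[(3-methylbut-2-en-1-yl)oxy]phenyl}-7-(prop-2-en-1-yloxy)-4H-chromen-4-one, via dienylketene 14 (not isolated), via 4aH-chromene-4,5-dione 15 (not isolated)
Conditions: toluene (0.02 M, degassed), 110 °C, Ar, 1–3 h
Reagents that add atoms: none
Why: Heating opens the cyclobutenone by conrotatory 4π electrocyclic cleavage of the C(OMe)–C(=O) bond; the donor methoxy group rotates outward, so the pyranonyl group turns inward and the (Z)-dienylketene 14 holds its ketene carbon next to C5 of the pyranone. A 6π electrocyclisation then joins the ketene carbon to pyranone C5 (the future C4a–C5 bond) and closes ring A as cyclohexadienone 15, whose C4a–H lies between two carbonyls and should shift to oxygen at once to give the chelated 5-OH phenol 16. The closest known reaction type is the thermal ring expansion of squarate-derived 4-aryl- and 4-heteroaryl-4-alkoxycyclobutenones to hydroquinone monoethers (Liebeskind–Moore benzannulation), here with the C5=C6 bond of a 4-pyranone in the place of the arene. Ring A closes by disrotatory 6π electrocyclisation of a trienyl system whose third double bond is the pyranone C5=C6 bond; no stereocentre survives, since the quaternary centre of 13 and C4a of 15 both become sp2. The step needs the right torquoselectivity and ring closure ahead of any Claisen shift of the allyl ethers: the first is secured by the methoxy donor on the carbinol carbon, the second by the temperature, which lies well below that of allyl vinyl or allyl aryl ether rearrangements. The substitution pattern needs no selectivity here, because the carbinol carbon bonded to C8a can only become C8 and the former vinylogous-ester carbonyl can only become C5.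

Step 8
Reactants: 16 3-[(tert-butyldimethylsilyl)oxy]-5-hydroxy-8-methoxy-2-{4-[(3-methylbut-2-en-1-yl)oxy]phenyl}-7-(prop-2-en-1-yloxy)-4H-chromen-4-one
Product: 18 3,5,7-trihydroxy-8-methoxy-2-{4-[(3-methylbut-2-en-1-yl)oxy]phenyl}-4H-chromen-4-one (3,5,7-trihydroxy-8-methoxy-4'-prenyloxyflavone), via 7-O-allyl flavonol 17 (not isolated)
Conditions: Pd(PPh3)4 (5 mol %), K2CO3 (3 equiv), degassed MeOH/THF (3:1), rt, Ar; then aq. NH4Cl
Reagents that add atoms: none
Why: Basic methanolysis should cleave the silyl ether of the acidic 3-enol, and Tsuji–Trost deallylation should free O7, since zerovalent palladium ionises the terminal allyl ether of the vinylogous acid far faster than the trisubstituted prenyl ether and methanol captures the π-allyl fragment; no acid meets the prenyl ether.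

**Compound list**

1 | 4-iodophenol | Oc1ccc(I)cc1 | starting material
2 | 1-iodo-4-[(3-methylbut-2-en-1-yl)oxy]benzene | CC(C)=CCOc1ccc(I)cc1 | intermediate
3 | 3-hydroxy-4H-pyran-4-one (pyromeconic acid) | O=C1C=COC=C1O | starting material
4 | 3-[(tert-butyldimethylsilyl)oxy]-4H-pyran-4-one | O=C1C=COC=C1O[Si](C)(C)C(C)(C)C | intermediate
5 | bis{3-[(tert-butyldimethylsilyl)oxy]-4-oxo-4H-pyran-2-yl}zinc (as its MgCl2/LiCl complex) | CC(C)(C)[Si](C)(C)OC1=C([Zn]C2=C(O[Si](C)(C)C(C)(C)C)C(=O)C=CO2)OC=CC1=O | intermediate (not isolated)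
6 | 3-[(tert-butyldimethylsilyl)oxy]-2-{4-[(3-methylbut-2-en-1-yl)oxy]phenyl}-4H-pyran-4-one | O=C1C=COC(c2ccc(OCC=C(C)C)cc2)=C1O[Si](C)(C)C(C)(C)C | intermediate
7 | squaric acid (3,4-dihydroxycyclobut-3-ene-1,2-dione) | OC1=C(O)C(=O)C1=O | starting material
8 | 3,4-bis(prop-2-en-1-yloxy)cyclobut-3-ene-1,2-dione (diallyl squarate) | C=CCOC1=C(OCC=C)C(=O)C1=O | intermediate
9 | (±)-4-hydroxy-2,3-bis(prop-2-en-1-yloxy)cyclobut-2-en-1-one (racemic) | C=CCOC1=C(OCC=C)C(O)C1=O | intermediate (not isolated)
10 | 3-(prop-2-en-1-yloxy)cyclobut-3-ene-1,2-dione (allyl semisquarate) | C=CCOC1=CC(=O)C1=O | intermediate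
11 | {5-[(tert-butyldimethylsilyl)oxy]-6-{4-[(3-methylbut-2-en-1-yl)oxy]phenyl}-4-oxo-4H-pyran-2-yl}lithium (6-lithio derivative of 6) | [Li]C1=CC(=O)C(O[Si](C)(C)C(C)(C)C)=C(c2ccc(OCC=C(C)C)cc2)O1 | intermediate (not isolated)
12 | lithium (±)-1-{5-[(tert-butyldimethylsilyl)oxy]-6-{4-[(3-methylbut-2-en-1-yl)oxy]phenyl}-4-oxo-4H-pyran-2-yl}-4-oxo-2-(prop-2-en-1-yloxy)cyclobut-2-en-1-olate (racemic) | [Li]OC1(C(OCC=C)=CC1=O)C2=CC(=O)C(O[Si](C)(C)C(C)(C)C)=C(c3ccc(OCC=C(C)C)cc3)O2 | intermediate (not isolated)
13 | (±)-3-[(tert-butyldimethylsilyl)oxy]-6-[1-methoxy-4-oxo-2-(prop-2-en-1-yloxy)cyclobut-2-en-1-yl]-2-{4-[(3-methylbut-2-en-1-yl)oxy]phenyl}-4H-pyran-4-one (racemic) | COC1(C(OCC=C)=CC1=O)C2=CC(=O)C(O[Si](C)(C)C(C)(C)C)=C(c3ccc(OCC=C(C)C)cc3)O2 | intermediate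
14 | (Z)-4-{5-[(tert-butyldimethylsilyl)oxy]-6-{4-[(3-methylbut-2-en-1-yl)oxy]phenyl}-4-oxo-4H-pyran-2-yl}-4-methoxy-3-(prop-2-en-1-yloxy)buta-1,3-dien-1-one (dienylketene; pyranonyl cis to the ketenyl group) | O=C=C/C(OCC=C)=C(OC)\C1=CC(=O)C(O[Si](C)(C)C(C)(C)C)=C(c2ccc(OCC=C(C)C)cc2)O1 | intermediate (not isolated)
15 | (±)-3-[(tert-butyldimethylsilyl)oxy]-8-methoxy-2-{4-[(3-methylbut-2-en-1-yl)oxy]phenyl}-7-(prop-2-en-1-yloxy)-4aH-chromene-4,5-dione (racemic) | COC1=C2OC(c3ccc(OCC=C(C)C)cc3)=C(O[Si](C)(C)C(C)(C)C)C(=O)C2C(=O)C=C1OCC=C | intermediate (not isolated)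
16 | 3-[(tert-butyldimethylsilyl)oxy]-5-hydroxy-8-methoxy-2-{4-[(3-methylbut-2-en-1-yl)oxy]phenyl}-7-(prop-2-en-1-yloxy)-4H-chromen-4-one | COc1c(OCC=C)cc(O)c2c(=O)c(O[Si](C)(C)C(C)(C)C)c(-c3ccc(OCC=C(C)C)cc3)oc12 | intermediate
17 | 3,5-dihydroxy-8-methoxy-2-{4-[(3-methylbut-2-en-1-yl)oxy]phenyl}-7-(prop-2-en-1-yloxy)-4H-chromen-4-one | COc1c(OCC=C)cc(O)c2c(=O)c(O)c(-c3ccc(OCC=C(C)C)cc3)oc12 | intermediate (not isolated)
18 | 3,5,7-trihydroxy-8-methoxy-2-{4-[(3-methylbut-2-en-1-yl)oxy]phenyl}-4H-chromen-4-one | COc1c(O)cc(O)c2c(=O)c(O)c(-c3ccc(OCC=C(C)C)cc3)oc12 | target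

**Count and risks**

Total steps: 8. Longest linear sequence: 5 steps (3 → 4 → 6 → 13 → 16 → 18; the branch 7 → 8 → 10 → 13 → 16 → 18 is equally long).

The three steps most likely to fail:

Step 6. The base may deprotonate C5 (directed by the carbonyl) instead of C6, the lithiated pyranone 11 may add to unreacted 6, or MeOTf may methylate the pyranone carbonyl. The fallback sets out from 6 and returns at 13. Zincation of 6 with TMP2Zn·2MgCl2·2LiCl in THF at −30 °C, whose regiochemistry (the C–H α to the ring oxygen when MgCl2 complexes the carbonyl) is that of the C2 zincation of chromones, would give bis{5-[(tert-butyldimethylsilyl)oxy]-6-{4-[(3-methylbut-2-en-1-yl)oxy]phenyl}-4-oxo-4H-pyran-2-yl}zinc F1 in solution. Iodine at −30 °C would convert F1 into the stable 3-[(tert-butyldimethylsilyl)oxy]-6-iodo-2-{4-[(3-methylbut-2-en-1-yl)oxy]phenyl}-4H-pyran-4-one F2 after thiosulfate work-up. Iodine–magnesium exchange of F2 with iPrMgCl·LiCl at −78 °C would give {5-[(tert-butyldimethylsilyl)oxy]-6-{4-[(3-methylbut-2-en-1-yl)oxy]phenyl}-4-oxo-4H-pyran-2-yl}magnesium chloride F3 as a reagent of the class known to add to squarate carbonyls. Addition of F3 to 10 and aqueous quench would give (±)-3-[(tert-butyldimethylsilyl)oxy]-6-[1-hydroxy-4-oxo-2-(prop-2-en-1-yloxy)cyclobut-2-en-1-yl]-2-{4-[(3-methylbut-2-en-1-yl)oxy]phenyl}-4H-pyran-4-one F4 as the free tertiary alcohol, and MeI/Ag2O in CH2Cl2 in the dark would methylate F4 to 13.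

Step 3. Zincation may occur at C6 rather than C2, the hindered ortho-silyloxy organozinc may couple slowly, or the silyl group may be lost. The fallback sets out from 3 and 2 and returns at 6. Bromination of 3 with NBS in MeCN at 0 °C, ortho to the enol, would give 2-bromo-3-hydroxy-4H-pyran-4-one F5 with the halogen at the future aryl position, and TBSCl/imidazole in DMF would convert F5 into 2-bromo-3-[(tert-butyldimethylsilyl)oxy]-4H-pyran-4-one F6 as the coupling partner. Miyaura borylation of 2 (bis(pinacolato)diboron, Pd(dppf)Cl2, KOAc, dioxane, 80 °C) would give 4,4,5,5-tetramethyl-2-{4-[(3-methylbut-2-en-1-yl)oxy]phenyl}-1,3,2-dioxaborolane F7 as the ring B donor. Suzuki–Miyaura coupling of F6 with F7 (Pd(dppf)Cl2, anhydrous K3PO4, dioxane, 80 °C) would give 6 with the aryl position fixed by the bromine.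

Step 8. Zerovalent palladium may ionise the prenyl ether beside the allyl ether, or the π-allyl complex may C-allylate the electron-rich ring A. The fallback sets out from 16 and returns at 18. Isomerisation of the terminal allyl ether with hydrogen-activated [Ir(cod)(PMePh2)2]PF6 in THF at rt, a catalyst that leaves trisubstituted allyl ethers alone, would give 3-[(tert-butyldimethylsilyl)oxy]-5-hydroxy-8-methoxy-2-{4-[(3-methylbut-2-en-1-yl)oxy]phenyl}-7-[(E)-prop-1-en-1-yloxy]-4H-chromen-4-one F8 as the enol ether. Brief treatment of F8 with 0.5 M HCl in THF/MeOH/H2O at 0 °C → rt would then hydrolyse the enol ether and the silyl ether to 18.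

Step 7 is judged less exposed than these three: its reaction type is the best precedented of the ring A operations and it needs no regiochemical selectivity of its own.

**Further compounds**

F1 | step 6 | bis{5-[(tert-butyldimethylsilyl)oxy]-6-{4-[(3-methylbut-2-en-1-yl)oxy]phenyl}-4-oxo-4H-pyran-2-yl}zinc | [Zn](C1=CC(=O)C(O[Si](C)(C)C(C)(C)C)=C(c2ccc(OCC=C(C)C)cc2)O1)C3=CC(=O)C(O[Si](C)(C)C(C)(C)C)=C(c4ccc(OCC=C(C)C)cc4)O3
F2 | step 6 | 3-[(tert-butyldimethylsilyl)oxy]-6-iodo-2-{4-[(3-methylbut-2-en-1-yl)oxy]phenyl}-4H-pyran-4-one | IC1=CC(=O)C(O[Si](C)(C)C(C)(C)C)=C(c2ccc(OCC=C(C)C)cc2)O1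
F3 | step 6 | {5-[(tert-butyldimethylsilyl)oxy]-6-{4-[(3-methylbut-2-en-1-yl)oxy]phenyl}-4-oxo-4H-pyran-2-yl}magnesium chloride | Cl[Mg]C1=CC(=O)C(O[Si](C)(C)C(C)(C)C)=C(c2ccc(OCC=C(C)C)cc2)O1
F4 | step 6 | (±)-3-[(tert-butyldimethylsilyl)oxy]-6-[1-hydroxy-4-oxo-2-(prop-2-en-1-yloxy)cyclobut-2-en-1-yl]-2-{4-[(3-methylbut-2-en-1-yl)oxy]phenyl}-4H-pyran-4-one (racemic) | OC1(C(OCC=C)=CC1=O)C2=CC(=O)C(O[Si](C)(C)C(C)(C)C)=C(c3ccc(OCC=C(C)C)cc3)O2
F5 | step 3 | 2-bromo-3-hydroxy-4H-pyran-4-one | O=C1C=COC(Br)=C1O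
F6 | step 3 | 2-bromo-3-[(tert-butyldimethylsilyl)oxy]-4H-pyran-4-one | O=C1C=COC(Br)=C1O[Si](C)(C)C(C)(C)C
F7 | step 3 | 4,4,5,5-tetramethyl-2-{4-[(3-methylbut-2-en-1-yl)oxy]phenyl}-1,3,2-dioxaborolane | CC(C)=CCOc1ccc(cc1)B1OC(C)(C)C(C)(C)O1
F8 | step 8 | 3-[(tert-butyldimethylsilyl)oxy]-5-hydroxy-8-methoxy-2-{4-[(3-methylbut-2-en-1-yl)oxy]phenyl}-7-[(E)-prop-1-en-1-yloxy]-4H-chromen-4-one | COc1c(O/C=C/C)cc(O)c2c(=O)c(O[Si](C)(C)C(C)(C)C)c(-c3ccc(OCC=C(C)C)cc3)oc12
A1 | direct plan | 2,4,6-trihydroxybenzaldehyde | O=Cc1c(O)cc(O)cc1O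
A2 | direct plan | 2-hydroxy-3-methoxy-4,6-bis(methoxymethoxy)benzaldehyde | O=Cc1c(O)c(OC)c(OCOC)cc1OCOC
A3 | direct plan | methyl (±)-2-hydroxy-2-{4-[(3-methylbut-2-en-1-yl)oxy]phenyl}acetate (racemic) | COC(=O)C(O)c1ccc(OCC=C(C)C)cc1
A4 | direct plan | methyl (±)-2-[2-formyl-6-methoxy-3,5-bis(methoxymethoxy)phenoxy]-2-{4-[(3-methylbut-2-en-1-yl)oxy]phenyl}acetate (racemic) | COC(=O)C(Oc1c(C=O)c(OCOC)cc(OCOC)c1OC)c1ccc(OCC=C(C)C)cc1
A5 | direct plan | 3-hydroxy-8-methoxy-5,7-bis(methoxymethoxy)-2-{4-[(3-methylbut-2-en-1-yl)oxy]phenyl}-4H-chromen-4-one | COc1c(OCOC)cc(OCOC)c2c(=O)c(O)c(-c3ccc(OCC=C(C)C)cc3)oc12
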